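Target ⇐ fluoride deprotection ⇐ Still–Gennari olefination (Z-acetoxyangelate on the ring O-acyl carbon) ⇐ Pd alkoxycarbonylation of a 1-bromovinyl group (acrylate) ⇐ equatorial hydride delivery to a cyclohexanone.
Enabling feature: in the cyclohexane ring, the quaternary carbon (C10: CH3, CH=CH2) and the acyloxy-bearing CH (C8) are separated only by the ring CH2 (C9). At the C8-ketone level, CH2=CH–C10–C9H2–C8=O is a γ,δ-unsaturated ketone, the retron of a Claisen rearrangement.
Cyclohexanone ⇐ [3,3] ring contraction (8 → 6) of a 2-methylene-3,4,5,8-tetrahydro-2H-oxocine, whose ring holds O, C2, C1=C10, C5, C6, C7, C8 and whose exocyclic CH2 becomes C9 ⇐ Tebbe methylenation of the (Z)-allylic eight-membered lactone.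
Lactone ⇐ RCM of an allyl ester ⇐ group-selective iodolactonisation (sets C5, masks the later C4 side chain as an oxirane) ⇐ Evans syn aldol (sets C6, C7) of a 3-bromobut-3-enoyl imide with achiral bis(isopropenyl)acetaldehyde.
Order of ring formation: δ-lactone (temporary) → oxirane (temporary) → oxocinone → methyleneoxocine → cyclohexane.

Key step: step 12

Locants: C1–C15 are elemane locants. The ring is C5–C10. C10 carries CH3 (C14) and vinyl (C1=C2), C9 is the ring CH2, C8 carries O-acyl, C7 carries C11(=C13)–C12, C6 carries OH, and C5 carries C4(=C3)–C15.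
Assumption: the configuration drawn at the transient oxygenated carbon C4 in 13–17 is the one expected from the chair transition state. It has no consequence, because C4 becomes sp2 in step 10.

Step 1
Reactants: 1 2,4-dimethylpenta-1,3-diene
Product: 4 3-methyl-2-(prop-1-en-2-yl)but-3-en-1-ol, via 2,4-dimethylpentadienylpotassium 2 (not isolated), via 2,4-dimethylpentadienylmagnesium bromide 3 (not isolated)
Conditions: n-BuLi, KOt-Bu, THF/hexane, −78 → −20 °C; MgBr2·OEt2, −78 °C; CH2O (gas from paraformaldehyde), −78 → 0 °C; H2O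
Reagents that add atoms: formaldehyde, C=O
Why: γ-selective carbonyl addition of a pentadienylmagnesium reagent, in which the metal sits on a terminal CH2 and the central carbon attacks formaldehyde through a six-membered SE2′ transition state, should give the skipped diene with no stereocentre.

Step 2
Reactants: 4 3-methyl-2-(prop-1-en-2-yl)but-3-en-1-ol
Product: 5 3-methyl-2-(prop-1-en-2-yl)but-3-enal
Conditions: Dess–Martin periodinane, NaHCO3, CH2Cl2, 0 °C; used at once
Reagents that add atoms: none
Why: the buffered Dess–Martin oxidation is neutral enough to keep both double bonds out of conjugation, and since 5 is achiral its acidic α-H carries no stereochemical risk.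

Step 3
Reactants: 6 3-bromobut-3-enoic acid; 7 (S)-4-benzyloxazolidin-2-one
Product: 9 (S)-4-benzyl-3-(3-bromobut-3-enoyl)oxazolidin-2-one, via mixed pivalic anhydride 8 (not isolated)
Conditions: PivCl, Et3N, THF, −20 °C; then 7, LiCl, −20 °C → rt
Reagents that add atoms: none
Why: N-acylation through the mixed pivalic anhydride with LiCl activation needs no strong base and leaves the stereocentre of 7 untouched.

Step 4
Reactants: 9 (S)-4-benzyl-3-(3-bromobut-3-enoyl)oxazolidin-2-one; 5 3-methyl-2-(prop-1-en-2-yl)but-3-enal
Product: 11 (S)-4-benzyl-3-[(2S,3R)-2-(1-bromovinyl)-3-hydroxy-5-methyl-4-(prop-1-en-2-yl)hex-5-enoyl]oxazolidin-2-one, via (Z)-dibutylboron enolate 10 (not isolated)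
Conditions: n-Bu2BOTf, Et3N, CH2Cl2, −78 → 0 °C; 5, −78 → 0 °C; MeOH, pH 7 buffer, H2O2, 0 °C
Reagents that add atoms: none
Why: in the Evans syn aldol reaction the (Z)-boron enolate reacts at its α-carbon through a Zimmerman–Traxler chair on the face away from the benzyl group, which sets C7 and C6 (syn) and leaves the 1-bromovinyl group unconjugated.

Step 5
Reactants: 11 aldol adduct
Product: 12 (2S,3R)-2-(1-bromovinyl)-3-hydroxy-5-methyl-4-(prop-1-en-2-yl)hex-5-enoic acid
Conditions: LiOH, H2O2, THF/H2O, 0 °C; Na2SO3; HCl to pH 2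
Reagents that add atoms: hydrogen peroxide (as LiOOH), OO
Why: hydroperoxide-mediated cleavage of the exocyclic imide carbonyl should remove the auxiliary without retro-aldol reaction or epimerisation at C7.

Step 6
Reactants: 12 hydroxy acid
Product: 13 (3S,4R,5R,6R)-3-(1-bromovinyl)-4-hydroxy-6-(iodomethyl)-6-methyl-5-(prop-1-en-2-yl)tetrahydro-2H-pyran-2-one
Conditions: I2, NaHCO3, MeCN, 0 °C, dark
Reagents that add atoms: iodine, II
Why: in this iodolactonisation (6-exo-trig, anti addition) the carboxylate can reach only one of the two diastereotopic isopropenyl groups through a chair with bromovinyl, OH and the spectator isopropenyl all equatorial, which fixes C5 (spectator isopropenyl trans to OH on the lactone) and, with CH2I equatorial, the transient centre C4.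

Step 7
Reactants: 13 iodolactone
Product: 14 4-O-triethylsilyl ether of 13
Conditions: TESOTf, 2,6-lutidine, CH2Cl2, −78 → 0 °C
Reagents that add atoms: triethylsilyl triflate, CC[Si](CC)(CC)OS(=O)(=O)C(F)(F)F
Why: silylation of the hindered secondary alcohol with a silyl triflate and a non-nucleophilic base touches neither the iodolactone nor any stereocentre.

Step 8
Reactants: 14 silylated iodolactone
Product: 16 allyl 2-(1-bromovinyl)-5-methyl-4-(2-methyloxiran-2-yl)-3-(triethylsilyloxy)hex-5-enoate (C5/C6/C7 as in 30), via iodohydrin allyl ester 15 (not isolated)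
Conditions: K2CO3, allyl alcohol, 0 °C → rt
Reagents that add atoms: allyl alcohol, C=CCO
Why: base-catalysed transesterification of the lactone followed by 3-exo-tet closure of the released tertiary alkoxide onto CH2I (the classical iodolactone-to-epoxy-ester conversion) is irreversible, installs the allyl ester, keeps the C4–O bond and masks the second 1,1-disubstituted alkene against metathesis.

Step 9
Reactants: 16 epoxy allyl ester
Product: 17 (Z)-3-(1-bromovinyl)-6-methyl-5-(2-methyloxiran-2-yl)-4-(triethylsilyloxy)-3,4,5,8-tetrahydro-2H-oxocin-2-one (3,4-trans; 4,5-cis)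
Conditions: Hoveyda–Grubbs II (10 mol %), PhMe (1 mM), 80 °C, Ar sparge
Reagents that add atoms: none
Why: in this ring-closing metathesis only the allyl group and the remaining isopropenyl group are active (bromoalkene and oxirane are spectators), and the eight-membered ring can hold only the (Z)-trisubstituted alkene.

Step 10
Reactants: 17 epoxy lactone
Product: 18 (Z)-3-(1-bromovinyl)-5-[3-(tert-butyldimethylsilyloxy)prop-1-en-2-yl]-6-methyl-4-(triethylsilyloxy)-3,4,5,8-tetrahydro-2H-oxocin-2-one (3,4-trans; 4,5-cis)
Conditions: TBSOTf, 2,6-lutidine, PhMe, −78 → 0 °C; then DBU, rt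
Reagents that add atoms: tert-butyldimethylsilyl triflate, CC(C)(C)[Si](C)(C)OS(=O)(=O)C(F)(F)F
Why: silyl-triflate-mediated isomerisation of a 2,2-disubstituted oxirane to the allylic silyl ether (O-silylation, C4–O ionisation at the tertiary carbon, then loss of a proton from the unhindered methyl group rather than the shielded tertiary C5–H) should give CH2=C4–C15H2OTBS and erase C4.

Step 11
Reactants: 18 eight-membered lactone
Product: 19 (Z)-3-(1-bromovinyl)-5-[3-(tert-butyldimethylsilyloxy)prop-1-en-2-yl]-6-methyl-2-methylene-4-(triethylsilyloxy)-3,4,5,8-tetrahydro-2H-oxocine (3,4-trans; 4,5-cis)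
Conditions: Tebbe reagent, pyridine, THF/PhMe, −40 → 0 °C; aq. NaOH; basic alumina
Reagents that add atoms: Tebbe reagent, [CH2-2].[Ti+4].[CH-]1C=CC=C1.[CH-]1C=CC=C1.C[Al](C)Cl
Why: in the Tebbe methylenation the non-basic titanium methylidene turns the lactone C=O into the exocyclic enol ether through an oxatitanacyclobutane without epimerising C7, and the silyl ethers and the bromoalkene are inert.

Step 12
Reactants: 19 2-methyleneoxocine
Product: 20 2-(1-bromovinyl)-4-[3-(tert-butyldimethylsilyloxy)prop-1-en-2-yl]-5-methyl-3-(triethylsilyloxy)-5-vinylcyclohexan-1-one (2,3-trans; 3,4-cis; vinyl trans to the C4 side chain)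
Conditions: PhMe (0.01 M), trace i-Pr2NEt, amine-washed sealed tube, 110–130 °C
Reagents that add atoms: none
Why: Proposed new method: on heating, the allyl vinyl ether array CH2=C8(–C7)–O–C2H2–C1H=C10 of 19 should undergo a concerted, suprafacial [3,3]-sigmatropic (Claisen) shift; because only the enol-ether CH2 (future C9) is exocyclic while C8, O, C2, C1 and C10 are ring members, making C9–C10 and breaking O–C2 expels O, C2 and C1 from the ring and takes in C9, so that the eight-membered ring becomes the six-membered ring C5–C10 with C8=O and a vinyl group on C10. The closest known reaction types are the methylenation–Claisen sequence of allylic esters, the ring-enlarging Claisen rearrangement of 2-methylene-6-vinyltetrahydropyrans to cyclooctenones and the four-atom ring contraction of macrolactone ketene acetals (alicyclic Ireland–Claisen); a two-atom contraction of a 2-methyleneoxocine has not been shown. The single ring that closes, the cyclohexanone, does so transannularly (6-exo at the trisubstituted alkene, enol-exo at C8) through a chair pericyclic array sharing C8–C9–C10 with a chair carbocycle, a bicyclo[3.3.1]nonane-like transition state that is within reach only because the ring alkene is (Z), which puts the C5 tether on the axial-like position of C10. The only new stereocentre, quaternary C10, is controlled by the resident centres: the O–C2–C1 bridge (future vinyl) is necessarily axial, C6–OTES on the central tether atom must point exo (equatorial) because the endo position collides with C2H2, and this places the bromovinyl group equatorial and the C5 side chain axial and anti to the new vinyl group, i.e. vinyl trans to O6 and to C4 as in 30. The step needs this π-facial selectivity, secured by the exo-OTES/equatorial-bromovinyl preference (the other face would need both groups axial), and chemoselectivity, secured because 19 holds no second 1,5-dienyl array and because amine-washed glass suppresses protonation of the enol ether. Strain release from the medium ring and formation of C=O make the shift irreversible, and the divinylcyclohexane unit of 20 is the stable side of the elemane/germacrane Cope equilibrium.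

Step 13
Reactants: 20 cyclohexanone
Product: 21 2-(1-bromovinyl)-4-[3-(tert-butyldimethylsilyloxy)prop-1-en-2-yl]-5-methyl-3-(triethylsilyloxy)-5-vinylcyclohexan-1-ol (OH cis to bromovinyl; cis to vinyl)
Conditions: L-Selectride, THF, −78 °C; H2O
Reagents that add atoms: none
Why: in this ketone reduction with a bulky trialkylborohydride, the chair with OTES and bromovinyl equatorial has an axial vinyl group on C10 that blocks the axial trajectory, so hydride should enter equatorially and give the axial C8 alcohol, cis to the C7 side chain and to the vinyl group.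

Step 14
Reactants: 22 ethyl 2-[bis(2,2,2-trifluoroethoxy)phosphoryl]propanoate
Product: 23 2-[bis(2,2,2-trifluoroethoxy)phosphoryl]propanoic acid
Conditions: LiOH (1.0 equiv), THF/H2O, 0 °C; HCl
Reagents that add atoms: lithium hydroxide, [Li+].[OH-]
Why: chemoselective saponification of the carboxylic ester with one equivalent of hydroxide at 0 °C should spare the P–O trifluoroethyl esters, and the racemic α-carbon is lost in step 18.

Step 15
Reactants: 21 cyclohexanol; 23 phosphonopropanoic acid
Product: 24 C8 2-[bis(2,2,2-trifluoroethoxy)phosphoryl]propanoate of 21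
Conditions: DCC, DMAP (cat.), CH2Cl2, 0 °C → rt
Reagents that add atoms: none
Why: the Steglich esterification acylates the only free hydroxyl group without touching a ring stereocentre, and the epimer mixture at the phosphonate carbon is of no consequence.

Step 16
Reactants: 24 bromovinyl phosphonate ester
Product: 25 2-(trimethylsilyl)ethyl acrylate (C11=C13; C12 ester) derived from 24
Conditions: Pd(PPh3)4 (10 mol %), CO (1 atm), Me3SiCH2CH2OH, i-Pr2NEt, DMF, 60 °C
Reagents that add atoms: carbon monoxide, [C-]#[O+]; 2-(trimethylsilyl)ethanol, C[Si](C)(C)CCO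
Why: palladium-catalysed alkoxycarbonylation of an alkenyl bromide (oxidative addition, CO insertion, alcoholysis) should turn the 1-bromovinyl group into the 2-substituted acrylate, and with O6 and O8 blocked no lactone can form.

Step 17
Reactants: 26 (Z)-but-2-ene-1,4-diyl diacetate
Product: 27 2-oxoethyl acetate
Conditions: O3, CH2Cl2, −78 °C; Me2S
Reagents that add atoms: ozone, [O-][O+]=O
Why: ozonolysis with reductive work-up cleaves the symmetrical alkene into two molecules of 27.

Step 18
Reactants: 25 phosphonate ester; 27 2-oxoethyl acetate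
Product: 29 fully protected target (C8 (Z)-4-acetoxy-2-methylbut-2-enoate; C12 TMSE ester; O6-TES; O15-TBS), via potassium phosphonate carbanion 28 (not isolated)
Conditions: KHMDS, 18-crown-6, THF, −78 °C; then 27, −78 °C
Reagents that add atoms: none
Why: in the Still–Gennari olefination the electron-poor bis(trifluoroethyl) phosphonate with a dissociated potassium counter-ion eliminates fast from the kinetic adduct, which should give the (Z)-trisubstituted enoate while the stabilised anion leaves the acrylate and C7–H alone.

Step 19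
Reactants: 29 fully protected target
Product: 30 (5S,6R,7S,8R,10R)-8-[(Z)-4-acetoxy-2-methylbut-2-enoyloxy]-6,15-dihydroxyelema-1,3,11(13)-trien-12-oic acid
Conditions: TASF, DMF, 0 °C → rt; pH 5 NaH2PO4 buffer
Reagents that add atoms: none
Why: in this fluoride-induced deprotection the TMSE ester fragments by β-elimination to a carboxylate that cannot lactonise, the TES and TBS ethers are cleaved in the same operation, and the nearly neutral fluoride source with a buffered work-up should spare the acetate, the enoate ester and all stereocentres.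

Compound list
1 | 2,4-dimethylpenta-1,3-diene | CC(C)=CC(C)=C | starting material
2 | 2,4-dimethylpentadienylpotassium | [K+].[CH2-]C(C)=CC(C)=C | intermediate
3 | 2,4-dimethylpentadienylmagnesium bromide | Br[Mg]CC(C)=CC(C)=C | intermediate
4 | 3-methyl-2-(prop-1-en-2-yl)but-3-en-1-ol | OCC(C(C)=C)C(C)=C | intermediate
5 | 3-methyl-2-(prop-1-en-2-yl)but-3-enal | O=CC(C(C)=C)C(C)=C | intermediate
6 | 3-bromobut-3-enoic acid | C=C(Br)CC(=O)O | starting material
7 | (S)-4-benzyloxazolidin-2-one | O=C1N[C@@H](Cc2ccccc2)CO1 | starting material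
8 | 3-bromobut-3-enoic pivalic anhydride | C=C(Br)CC(=O)OC(=O)C(C)(C)C | intermediate
9 | (S)-4-benzyl-3-(3-bromobut-3-enoyl)oxazolidin-2-one | C=C(Br)CC(=O)N1[C@@H](Cc2ccccc2)COC1=O | intermediate
10 | (Z)-dibutylboron enolate of 9 | C=C(Br)/C=C(\OB(CCCC)CCCC)N1[C@@H](Cc2ccccc2)COC1=O | intermediate
11 | Evans syn aldol adduct (2S,3R) | O=C1OC[C@H](Cc2ccccc2)N1C(=O)[C@@H](C(Br)=C)[C@H](O)C(C(C)=C)C(C)=C | intermediate
12 | (2S,3R)-2-(1-bromovinyl)-3-hydroxy-5-methyl-4-(prop-1-en-2-yl)hex-5-enoic acid | OC(=O)[C@@H](C(Br)=C)[C@H](O)C(C(C)=C)C(C)=C | intermediate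
13 | (3S,4R,5R,6R)-iodolactone | O=C1[C@@H](C(Br)=C)[C@H](O)[C@@H](C(C)=C)[C@](C)(CI)O1 | intermediate
14 | O-TES iodolactone | O=C1[C@@H](C(Br)=C)[C@H](O[Si](CC)(CC)CC)[C@@H](C(C)=C)[C@](C)(CI)O1 | intermediate
15 | iodohydrin allyl ester | C=CCOC(=O)[C@@H](C(Br)=C)[C@H](O[Si](CC)(CC)CC)[C@@H](C(C)=C)[C@@](C)(O)CI | intermediate
16 | epoxy allyl ester | C=CCOC(=O)[C@@H](C(Br)=C)[C@H](O[Si](CC)(CC)CC)[C@@H](C(C)=C)[C@]1(C)CO1 | intermediate
17 | (Z)-oxocinone with oxirane side chain | O=C1OC/C=C(/C)[C@@H]([C@]2(C)CO2)[C@@H](O[Si](CC)(CC)CC)[C@@H]1C(Br)=C | intermediate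
18 | (Z)-oxocinone with CH2=C–CH2OTBS side chain | O=C1OC/C=C(/C)[C@@H](C(=C)CO[Si](C)(C)C(C)(C)C)[C@@H](O[Si](CC)(CC)CC)[C@@H]1C(Br)=C | intermediate
19 | 2-methyleneoxocine | C=C1OC/C=C(/C)[C@@H](C(=C)CO[Si](C)(C)C(C)(C)C)[C@@H](O[Si](CC)(CC)CC)[C@@H]1C(Br)=C | intermediate
20 | ring-contracted cyclohexanone | C=C[C@@]1(C)CC(=O)[C@@H](C(Br)=C)[C@H](O[Si](CC)(CC)CC)[C@@H]1C(=C)CO[Si](C)(C)C(C)(C)C | intermediate
21 | axial C8 alcohol | C=C[C@@]1(C)C[C@@H](O)[C@@H](C(Br)=C)[C@H](O[Si](CC)(CC)CC)[C@@H]1C(=C)CO[Si](C)(C)C(C)(C)C | intermediate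
22 | ethyl 2-[bis(2,2,2-trifluoroethoxy)phosphoryl]propanoate | CCOC(=O)C(C)P(=O)(OCC(F)(F)F)OCC(F)(F)F | starting material
23 | 2-[bis(2,2,2-trifluoroethoxy)phosphoryl]propanoic acid | OC(=O)C(C)P(=O)(OCC(F)(F)F)OCC(F)(F)F | intermediate
24 | C8 phosphonopropanoate, bromovinyl | C=C[C@@]1(C)C[C@@H](OC(=O)C(C)P(=O)(OCC(F)(F)F)OCC(F)(F)F)[C@@H](C(Br)=C)[C@H](O[Si](CC)(CC)CC)[C@@H]1C(=C)CO[Si](C)(C)C(C)(C)C | intermediate
25 | C8 phosphonopropanoate, TMSE acrylate | C=C[C@@]1(C)C[C@@H](OC(=O)C(C)P(=O)(OCC(F)(F)F)OCC(F)(F)F)[C@@H](C(=C)C(=O)OCC[Si](C)(C)C)[C@H](O[Si](CC)(CC)CC)[C@@H]1C(=C)CO[Si](C)(C)C(C)(C)C | intermediate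
26 | (Z)-but-2-ene-1,4-diyl diacetate | CC(=O)OC/C=C\COC(C)=O | starting material
27 | 2-oxoethyl acetate | CC(=O)OCC=O | intermediate
28 | potassium phosphonate carbanion of 25 | [K+].C=C[C@@]1(C)C[C@@H](OC(=O)[C-](C)P(=O)(OCC(F)(F)F)OCC(F)(F)F)[C@@H](C(=C)C(=O)OCC[Si](C)(C)C)[C@H](O[Si](CC)(CC)CC)[C@@H]1C(=C)CO[Si](C)(C)C(C)(C)C | intermediate
29 | fully protected target | C=C[C@@]1(C)C[C@@H](OC(=O)/C(C)=C\COC(C)=O)[C@@H](C(=C)C(=O)OCC[Si](C)(C)C)[C@H](O[Si](CC)(CC)CC)[C@@H]1C(=C)CO[Si](C)(C)C(C)(C)C | intermediate
30 | CNP0261293.1 | C=C[C@@]1(C)C[C@@H](OC(=O)/C(C)=C\COC(C)=O)[C@@H](C(=C)C(=O)O)[C@H](O)[C@@H]1C(=C)CO | target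

Total step count: 19. Longest linear sequence: 16 (steps 1, 2, 4–13, 15, 16, 18, 19).

Steps most likely to fail

Step 12. The acid-sensitive enol ether may ionise or hydrolyse before it rearranges. The shift may also pass through a boat-like carbocycle with loss of facial selectivity at C10.

The fallback sets out from 18 and comes back at 20, and it makes the C9–C10 bond by allylic alkylation with a stabilised nucleophile. Lactone 18 would be opened by the lithium enolate of methyl acetate (Claisen-type acylation, THF, −78 °C) to the β-keto ester with a free (Z)-allylic alcohol F1. Methyl chloroformate and pyridine would convert this into the allylic methyl carbonate F2. Pd(PPh3)4 in THF at room temperature ionises the carbonate far faster than it inserts into the vinylic C–Br bond. It should therefore close the six-membered ring at the methyl-bearing allyl terminus (Tsuji–Trost, 6-exo) to the methyl 2-oxocyclohexanecarboxylate F3. Krapcho demethoxycarbonylation (LiCl, wet DMSO, 130 °C) then removes the activating ester and gives 20.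

Step 9. Intermolecular metathesis (oligomerisation) may outrun the slow closure of a strained eight-membered lactone onto a hindered 1,1-disubstituted alkene.

The fallback sets out from 13 and comes back at 17. It makes the alkene through an O6 tether and closes the lactone at the ester bond.
- Alcohol 13 would be silylated with allyloxy(chloro)diisopropylsilane (from i-Pr2SiCl2 and allyl alcohol, imidazole) to the mixed silyl ketal F4.
- Tethered RCM between two trans-diequatorial neighbours on the rigid lactone chair, helped by the long Si–O bonds, should give the dioxasilocine F5.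
- HF·pyridine would free the diol F6.
- TESOTf and 2,6-lutidine would give the bis(triethylsilyl) ether F7.
- PPTS in MeOH at 0 °C would remove only the primary allylic silyl group to give the hydroxy iodolactone F8.
- K2CO3 in dilute MeCN should then let the primary alkoxide attack the lactone carbonyl, and the released tertiary alkoxide closes the oxirane. This translactonisation is driven by epoxide formation and delivers 17.

Step 16. Oxidative addition at the hindered bromoalkene may be slow, and the trifluoroethyl phosphonate esters may undergo alcoholysis on prolonged heating with amine and alcohol.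

The fallback sets out from 24 and comes back at 25, and it builds C12 at the alcohol level. Stille coupling of 24 with (tributylstannyl)methanol (Pd(PPh3)4, dioxane, 80 °C) would give the allylic alcohol F9. MnO2 would oxidise it to the enal F10. Pinnick oxidation (NaClO2, NaH2PO4, 2-methylbut-2-ene) would give the acrylic acid F11. Steglich esterification with 2-(trimethylsilyl)ethanol then returns to 25.

Further compounds
F1 | step 12 | methyl β-keto ester with free (Z)-allylic alcohol | COC(=O)CC(=O)[C@@H](C(Br)=C)[C@H](O[Si](CC)(CC)CC)[C@H](C(=C)CO[Si](C)(C)C(C)(C)C)/C(C)=C\CO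
F2 | step 12 | allylic methyl carbonate of F1 | COC(=O)CC(=O)[C@@H](C(Br)=C)[C@H](O[Si](CC)(CC)CC)[C@H](C(=C)CO[Si](C)(C)C(C)(C)C)/C(C)=C\COC(=O)OC
F3 | step 12 | methyl 2-oxocyclohexanecarboxylate (9-methoxycarbonyl derivative of 20) | C=C[C@@]1(C)C(C(=O)OC)C(=O)[C@@H](C(Br)=C)[C@H](O[Si](CC)(CC)CC)[C@@H]1C(=C)CO[Si](C)(C)C(C)(C)C
F4 | step 9 | allyloxy(diisopropyl)silyl ether of 13 | O=C1[C@@H](C(Br)=C)[C@H](O[Si](C(C)C)(C(C)C)OCC=C)[C@@H](C(C)=C)[C@](C)(CI)O1
F5 | step 9 | dioxasilocine fused to the iodolactone | O=C1[C@@H](C(Br)=C)[C@@H]2O[Si](C(C)C)(C(C)C)OC/C=C(/C)[C@H]2[C@](C)(CI)O1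
F6 | step 9 | iodolactone diol with (Z)-allylic alcohol | O=C1[C@@H](C(Br)=C)[C@H](O)[C@@H](/C(C)=C\CO)[C@](C)(CI)O1
F7 | step 9 | bis(triethylsilyl) ether of F6 | O=C1[C@@H](C(Br)=C)[C@H](O[Si](CC)(CC)CC)[C@@H](/C(C)=C\CO[Si](CC)(CC)CC)[C@](C)(CI)O1
F8 | step 9 | O6-TES iodolactone with free (Z)-allylic alcohol | O=C1[C@@H](C(Br)=C)[C@H](O[Si](CC)(CC)CC)[C@@H](/C(C)=C\CO)[C@](C)(CI)O1
F9 | step 16 | C12 allylic alcohol | C=C[C@@]1(C)C[C@@H](OC(=O)C(C)P(=O)(OCC(F)(F)F)OCC(F)(F)F)[C@@H](C(=C)CO)[C@H](O[Si](CC)(CC)CC)[C@@H]1C(=C)CO[Si](C)(C)C(C)(C)C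
F10 | step 16 | C12 enal | C=C[C@@]1(C)C[C@@H](OC(=O)C(C)P(=O)(OCC(F)(F)F)OCC(F)(F)F)[C@@H](C(=C)C=O)[C@H](O[Si](CC)(CC)CC)[C@@H]1C(=C)CO[Si](C)(C)C(C)(C)C
F11 | step 16 | C12 acrylic acid | C=C[C@@]1(C)C[C@@H](OC(=O)C(C)P(=O)(OCC(F)(F)F)OCC(F)(F)F)[C@@H](C(=C)C(=O)O)[C@H](O[Si](CC)(CC)CC)[C@@H]1C(=C)CO[Si](C)(C)C(C)(C)C
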